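**Retrosynthetic overview**
1. Target 24 ⇐ oxidation of the C3 carbinol 23 ⇐ equatorial methyl addition to the ring B ketone 21.
2. Rings A (oxepane) and B (cyclohexane) ⇐ one TMSOTf-triggered diepoxide/enol silane cascade on 20 (O1–C2 and C5a–C6 bonds).
3. 20 ⇐ HWE union in the two-carbon linker of hydroazulene aldehyde 14 with diepoxy ketophosphonate 18 (geranyl bromide, Shi epoxidation).
4. 14 ⇐ Claisen transfer from a C7 carbinol ⇐ cycloheptenone 11 ⇐ syn-hydroboration of a tetrasubstituted cyclopentene ⇐ 7-endo MHAT radical cyclization ⇐ enal 3 from (S)-limonene.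
5. Ring order: D (cyclopentane, step 2), C (cycloheptane, step 6), then A and B together (step 16).

Assumption: the L-configured Shi ketone (enantiomer of the D-fructose-derived catalyst, made from L-sorbose) is available as a catalyst.
Locants: hydroazulene C1 = carbinol carbon, C3a/C8a = ring fusion, C4 = CMe2, C5 = linker-bearing carbon, C6 = methyl-bearing alkene carbon, then C7, C8. Benzoxepine: O1, C2 (CMe2), C3, C4, C5, C5a, C6, C7, C8, C9, C9a.

**Step 1**
Reactants: 1 (S)-(−)-limonene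
Product: 2 (3S)-6-oxo-3-(prop-1-en-2-yl)heptanal
Conditions: O3 (1.0 equiv), CH2Cl2/MeOH, −78 °C; then Me2S, −78 °C to rt
Reagents that add atoms: ozone, [O-][O+]=O
Why: Ozone attacks the electron-richer trisubstituted ring alkene faster than the 1,1-disubstituted isopropenyl group, so a chemoselective ozonolysis with reductive work-up opens only the ring and leaves the stereocenter untouched.

**Step 2**
Reactants: 2 keto aldehyde
Product: 3 (5R)-2-methyl-5-(prop-1-en-2-yl)cyclopent-1-ene-1-carbaldehyde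
Conditions: piperidine (cat.), AcOH (cat.), benzene, reflux (Dean–Stark)
Reagents that add atoms: none
Why: The aldehyde enamine adds to the methyl ketone and the adduct dehydrates (intramolecular aldol condensation) to the conjugated cyclopentene enal, ring D, with the non-epimerizable stereocenter retained.

**Step 3**
Reactants: 3 enal
Product: 4 [(5R)-2-methyl-5-(prop-1-en-2-yl)cyclopent-1-en-1-yl]methanol
Conditions: NaBH4, CeCl3·7H2O, MeOH, 0 °C
Reagents that add atoms: none
Why: Luche 1,2-reduction gives the primary allylic alcohol without touching either alkene.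

**Step 4**
Reactants: 4 allylic alcohol
Product: 5 (5R)-1-(chloromethyl)-2-methyl-5-(prop-1-en-2-yl)cyclopent-1-ene
Conditions: N-chlorosuccinimide, Me2S, CH2Cl2, −20 to 0 °C
Reagents that add atoms: N-chlorosuccinimide, ClN1C(=O)CCC1=O
Why: Corey–Kim chlorination activates the hydroxyl as an alkoxysulfonium ion that chloride displaces at the primary carbon, so no allylic transposition occurs.

**Step 5**
Reactants: 5 allylic chloride
Product: 6 3-methyl-1-[(5R)-2-methyl-5-(prop-1-en-2-yl)cyclopent-1-en-1-yl]but-3-en-2-one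
Conditions: CO (3 atm), tributyl(prop-1-en-2-yl)stannane, Pd2(dba)3 (2.5 mol %), PPh3, THF, 50 °C
Reagents that add atoms: carbon monoxide, [C-]#[O+]; tributyl(prop-1-en-2-yl)stannane, CCCC[Sn](CCCC)(CCCC)C(C)=C
Why: Carbonylative Stille coupling: the π-allylpalladium complex inserts CO at its unsubstituted terminus and then couples with the alkenylstannane, which installs the C7 ketone and the C5=C6 acceptor alkene in one operation.

**Step 6**
Reactants: 6 dienone
Product: 7 (3aR)-1,4,4,6-tetramethyl-2,3,3a,4,5,6,7,8-octahydroazulen-7-one (C1=C8a alkene; C6 epimers)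
Conditions: Fe(acac)3 (0.5 equiv), PhSiH3, EtOH/ethylene glycol 5:1, 0.02 M, 60 °C
Reagents that add atoms: none
Why: An iron hydride made from Fe(acac)3 and PhSiH3 transfers a hydrogen atom to the isopropenyl CH2 (Mukaiyama-type MHAT) and the tertiary C4 radical adds 7-endo to the unsubstituted enone terminus (intramolecular Giese reaction), which builds the CMe2 centre and ring C while the C6 centre formed here is erased in step 9.

**Step 7**
Reactants: 7 bicyclic ketone
Product: 8 (1S,3aS,8aS)-1,4,4,6-tetramethyldecahydroazulene-1,7-diol (C6 and C7 epimers)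
Conditions: BH3·THF (excess), THF, 0 °C to rt; then NaOH, H2O2, 0 °C to rt
Reagents that add atoms: hydrogen peroxide, OO
Why: Excess BH3 reduces the ketone and then adds syn across the tetrasubstituted alkene from the face opposite the C3a–C4 bond with boron on the less hindered C1 (Brown hydroboration–oxidation), which sets H-8a cis to H-3a and the tertiary C1 hydroxyl cis to H-8a.

**Step 8**
Reactants: 8 diol
Product: 9 (1S,3aS,8aS)-1-hydroxy-1,4,4,6-tetramethyldecahydroazulen-7-one (C6 epimers)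
Conditions: Dess–Martin periodinane, NaHCO3, CH2Cl2, 0 °C to rt
Reagents that add atoms: none
Why: Dess–Martin oxidation returns the secondary C7 carbinol to the ketone while the tertiary alcohol cannot be oxidized.

**Step 9**
Reactants: 9 hydroxy ketone
Product: 11 (1S,3aS,8aS)-1,4,4,6-tetramethyl-1-(trimethylsilyloxy)-2,3,3a,4,8,8a-hexahydroazulen-7(1H)-one, via bis(trimethylsilyl) enol ether 10 (not isolated)
Conditions: TMSOTf, Et3N, CH2Cl2, 0 °C to rt; then Pd(OAc)2 (1.1 equiv), MeCN, rt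
Reagents that add atoms: trimethylsilyl trifluoromethanesulfonate, C[Si](C)(C)OS(=O)(=O)C(F)(F)F
Why: Equilibrating silylation gives the more substituted C6=C7 silyl enol ether and caps the tertiary alcohol, and the palladium enolate then loses the C5 hydrogen (Saegusa–Ito oxidation) to give the 2-methylcycloheptenone.

**Step 10**
Reactants: 11 enone
Product: 12 (1S,3aS,7R,8aS)-1,4,4,6-tetramethyl-1-(trimethylsilyloxy)-1,2,3,3a,4,7,8,8a-octahydroazulen-7-ol
Conditions: NaBH4, CeCl3·7H2O, MeOH, −78 to −40 °C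
Reagents that add atoms: none
Why: Luche 1,2-reduction delivers hydride to the convex face (the face of H-3a and H-8a, away from the C1 methyl and ring D), which places the C7 hydroxyl on the concave face.

**Step 11**
Reactants: 12 allylic alcohol
Product: 14 2-[(1S,3aS,5R,8aS)-1,4,4,6-tetramethyl-1-(trimethylsilyloxy)-1,2,3,3a,4,5,8,8a-octahydroazulen-5-yl]acetaldehyde, via allyl vinyl ether 13 (not isolated)
Conditions: butyl vinyl ether, Pd(OCOCF3)2 (cat.), 4,7-diphenyl-1,10-phenanthroline, Et3N, 75 °C; then toluene, 180 °C (sealed tube)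
Reagents that add atoms: butyl vinyl ether, CCCCOC=C
Why: Transfer vinylation followed by Claisen rearrangement forms the C5–CH2 bond on the face that carried the C7 oxygen (suprafacial 1,3-chirality transfer), which sets C5 and moves the alkene to C6=C7.

**Step 12**
Reactants: 15 dimethyl (2-oxopropyl)phosphonate; 16 geranyl bromide
Product: 17 dimethyl [(5E)-6,10-dimethyl-2-oxoundeca-5,9-dien-1-yl]phosphonate
Conditions: NaH, THF, 0 °C; n-BuLi, 0 °C; then 16, 0 °C to rt; aq. NH4Cl
Reagents that add atoms: none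
Why: The terminal carbon of the β-ketophosphonate dianion is the more nucleophilic site and is alkylated by the allylic bromide in an SN2 reaction that keeps the E alkene.

**Step 13**
Reactants: 17 dienyl ketophosphonate
Product: 18 dimethyl {4-[(2S,3S)-3-{2-[(2S)-3,3-dimethyloxiran-2-yl]ethyl}-3-methyloxiran-2-yl]-2-oxobutyl}phosphonate
Conditions: L-configured Shi ketone (0.6 equiv), KHSO5 (as 2KHSO5·KHSO4·K2SO4), K2CO3, Bu4NHSO4, MeCN/CH2(OMe)2/aq. Na2B4O7–Na2EDTA buffer, 0 °C
Reagents that add atoms: potassium peroxymonosulfate, [K+].[O-]S(=O)(=O)OO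
Why: Shi asymmetric epoxidation: the chiral dioxirane adds oxygen to the same face of both trisubstituted alkenes through a spiro transition state, giving the (S,S) internal and (S) terminal epoxides.

**Step 14**
Reactants: 14 hydroazulene aldehyde; 18 diepoxy ketophosphonate
Product: 19 (4E)-1-[(2S,3S)-3-{2-[(2S)-3,3-dimethyloxiran-2-yl]ethyl}-3-methyloxiran-2-yl]-6-[(1S,3aS,5R,8aS)-1,4,4,6-tetramethyl-1-(trimethylsilyloxy)-1,2,3,3a,4,5,8,8a-octahydroazulen-5-yl]hex-4-en-3-one
Conditions: LiCl, i-Pr2NEt, MeCN, rt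
Reagents that add atoms: none
Why: Masamune–Roush Horner–Wadsworth–Emmons olefination joins the two fragments as the E-enone under conditions that spare epoxides and the silyl ether.

**Step 15**
Reactants: 19 enone
Product: 20 (3Z)-triethylsilyl enol ether of 19 (C=C between linker carbon and former carbonyl carbon)
Conditions: Et3SiH, RhCl(PPh3)3 (2 mol %), toluene, 50 °C
Reagents that add atoms: triethylsilane, CC[SiH](CC)CC
Why: Rhodium-catalysed 1,4-hydrosilylation of the enone gives the regiodefined (Z)-silyl enol ether, which fixes which α-carbon will act as the nucleophile.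

**Step 16**
Reactants: 20 diepoxy enol silane
Product: 21 (3S,5aS,6S,9aS)-2,2,5a-trimethyl-6-{2-[(1S,3aS,5R,8aS)-1,4,4,6-tetramethyl-1-(trimethylsilyloxy)-1,2,3,3a,4,5,8,8a-octahydroazulen-5-yl]ethyl}-3-(trimethylsilyloxy)octahydro-1-benzoxepin-7(2H)-one
Conditions: TMSOTf, 2,6-di-tert-butyl-4-methylpyridine, CH2Cl2, −78 °C; aq. NaHCO3
Reagents that add atoms: trimethylsilyl trifluoromethanesulfonate, C[Si](C)(C)OS(=O)(=O)C(F)(F)F
Why: In this biomimetic oxa-/carbacyclization cascade the silylated terminal epoxide is opened at its tertiary carbon by the internal epoxide oxygen (ring A) and the resulting epoxonium ion is opened at C5a with inversion by the enol silane through a chair transition state (ring B), so the trans fusion follows from the epoxide configurations and the equatorial C6 side chain from the Z-enol ether.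

**Step 17**
Reactants: 21 ring B ketone
Product: 23 (3S,5aS,6S,7R,9aS)-6-{2-[(1S,3aS,5R,8aS)-1-hydroxy-1,4,4,6-tetramethyl-1,2,3,3a,4,5,8,8a-octahydroazulen-5-yl]ethyl}-2,2,5a,7-tetramethyldecahydro-1-benzoxepine-3,7-diol, via bis(trimethylsilyl) ether 22 (not isolated)
Conditions: MeLi, CeCl3, THF, −78 °C; aq. work-up; then Bu4NF, THF, rt
Reagents that add atoms: methyllithium, [Li]C
Why: The organocerium reagent adds from the equatorial direction because axial attack is blocked by the syn-axial C5a methyl (1,2-addition under steric approach control), which gives the axial C7 alcohol, and fluoride then removes both silyl groups.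

**Step 18**
Reactants: 23 triol
Product: 24 target (5aS,6S,7R,9aS)-7-hydroxy-6-{2-[(1S,3aS,5R,8aS)-1-hydroxy-1,4,4,6-tetramethyl-1,2,3,3a,4,5,8,8a-octahydroazulen-5-yl]ethyl}-2,2,5a,7-tetramethyloctahydro-1-benzoxepin-3(2H)-one
Conditions: Dess–Martin periodinane, NaHCO3, CH2Cl2, 0 °C to rt
Reagents that add atoms: none
Why: Dess–Martin oxidation converts the only secondary alcohol into the oxepanone while both tertiary alcohols remain.

**Compound list**
1 | (S)-(−)-limonene | CC1=CC[C@H](CC1)C(C)=C | starting material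
2 | (3S)-6-oxo-3-(prop-1-en-2-yl)heptanal | CC(=O)CC[C@@H](CC=O)C(C)=C | intermediate
3 | (5R)-2-methyl-5-(prop-1-en-2-yl)cyclopent-1-ene-1-carbaldehyde | CC1=C(C=O)[C@H](CC1)C(C)=C | intermediate
4 | [(5R)-2-methyl-5-(prop-1-en-2-yl)cyclopent-1-en-1-yl]methanol | CC1=C(CO)[C@H](CC1)C(C)=C | intermediate
5 | (5R)-1-(chloromethyl)-2-methyl-5-(prop-1-en-2-yl)cyclopent-1-ene | CC1=C(CCl)[C@H](CC1)C(C)=C | intermediate
6 | 3-methyl-1-[(5R)-2-methyl-5-(prop-1-en-2-yl)cyclopent-1-en-1-yl]but-3-en-2-one | CC1=C(CC(=O)C(C)=C)[C@H](CC1)C(C)=C | intermediate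
7 | (3aR)-1,4,4,6-tetramethyl-2,3,3a,4,5,6,7,8-octahydroazulen-7-one (C6 epimers) | CC1=C2CC(=O)C(C)CC(C)(C)[C@H]2CC1 | intermediate
8 | (1S,3aS,8aS)-1,4,4,6-tetramethyldecahydroazulene-1,7-diol (cis-fused; 1-OH cis to H-8a; C6/C7 epimers) | CC1C(O)C[C@H]2[C@H](CC[C@]2(C)O)C(C)(C)C1 | intermediate
9 | (1S,3aS,8aS)-1-hydroxy-1,4,4,6-tetramethyldecahydroazulen-7-one (C6 epimers) | CC1C(=O)C[C@H]2[C@H](CC[C@]2(C)O)C(C)(C)C1 | intermediate
10 | trimethyl{[(1S,3aS,8aS)-1,4,4,6-tetramethyl-1-(trimethylsilyloxy)-1,2,3,3a,4,5,8,8a-octahydroazulen-7-yl]oxy}silane | CC1=C(O[Si](C)(C)C)C[C@H]2[C@H](CC[C@]2(C)O[Si](C)(C)C)C(C)(C)C1 | intermediate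
11 | (1S,3aS,8aS)-1,4,4,6-tetramethyl-1-(trimethylsilyloxy)-2,3,3a,4,8,8a-hexahydroazulen-7(1H)-one | O=C1C[C@H]2[C@H](CC[C@]2(C)O[Si](C)(C)C)C(C)(C)C=C1C | intermediate
12 | (1S,3aS,7R,8aS)-1,4,4,6-tetramethyl-1-(trimethylsilyloxy)-1,2,3,3a,4,7,8,8a-octahydroazulen-7-ol (7-OH trans to H-8a) | O[C@@H]1C[C@H]2[C@H](CC[C@]2(C)O[Si](C)(C)C)C(C)(C)C=C1C | intermediate
13 | (1S,3aS,7R,8aS)-7-(ethenyloxy)-1,4,4,6-tetramethyl-1-(trimethylsilyloxy)-1,2,3,3a,4,7,8,8a-octahydroazulene | C=CO[C@@H]1C[C@H]2[C@H](CC[C@]2(C)O[Si](C)(C)C)C(C)(C)C=C1C | intermediate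
14 | 2-[(1S,3aS,5R,8aS)-1,4,4,6-tetramethyl-1-(trimethylsilyloxy)-1,2,3,3a,4,5,8,8a-octahydroazulen-5-yl]acetaldehyde | CC1=CC[C@H]2[C@H](CC[C@]2(C)O[Si](C)(C)C)C(C)(C)[C@@H]1CC=O | intermediate
15 | dimethyl (2-oxopropyl)phosphonate | COP(=O)(OC)CC(C)=O | starting material
16 | geranyl bromide, (2E)-1-bromo-3,7-dimethylocta-2,6-diene | CC(C)=CCC/C(C)=C/CBr | starting material
17 | dimethyl [(5E)-6,10-dimethyl-2-oxoundeca-5,9-dien-1-yl]phosphonate | COP(=O)(OC)CC(=O)CC/C=C(\C)CCC=C(C)C | intermediate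
18 | dimethyl {4-[(2S,3S)-3-{2-[(2S)-3,3-dimethyloxiran-2-yl]ethyl}-3-methyloxiran-2-yl]-2-oxobutyl}phosphonate | COP(=O)(OC)CC(=O)CC[C@@H]1O[C@@]1(C)CC[C@@H]1OC1(C)C | intermediate
19 | (4E)-enone from 14 and 18 (name as in step 14) | CC1=CC[C@H]2[C@H](CC[C@]2(C)O[Si](C)(C)C)C(C)(C)[C@@H]1C/C=C/C(=O)CC[C@@H]1O[C@@]1(C)CC[C@@H]1OC1(C)C | intermediate
20 | (3Z)-triethylsilyl enol ether of 19 | CC1=CC[C@H]2[C@H](CC[C@]2(C)O[Si](C)(C)C)C(C)(C)[C@@H]1CC/C=C(\O[Si](CC)(CC)CC)CC[C@@H]1O[C@@]1(C)CC[C@@H]1OC1(C)C | intermediate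
21 | (3S,5aS,6S,9aS)-ring A/B ketone with 3-OTMS and hydroazulenylethyl side chain (name as in step 16) | CC1=CC[C@H]2[C@H](CC[C@]2(C)O[Si](C)(C)C)C(C)(C)[C@@H]1CC[C@H]1[C@]2(C)CC[C@H](O[Si](C)(C)C)C(C)(C)O[C@H]2CCC1=O | intermediate
22 | (3S,5aS,6S,7R,9aS)-7-methyl carbinol of 21, both silyl ethers intact | CC1=CC[C@H]2[C@H](CC[C@]2(C)O[Si](C)(C)C)C(C)(C)[C@@H]1CC[C@H]1[C@]2(C)CC[C@H](O[Si](C)(C)C)C(C)(C)O[C@H]2CC[C@@]1(C)O | intermediate
23 | (3S,5aS,6S,7R,9aS)-triol (name as in step 17) | CC1=CC[C@H]2[C@H](CC[C@]2(C)O)C(C)(C)[C@@H]1CC[C@H]1[C@]2(C)CC[C@H](O)C(C)(C)O[C@H]2CC[C@@]1(C)O | intermediate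
24 | CNP0194989.3 (name as in step 18) | CC1=CC[C@H]2[C@H](CC[C@]2(C)O)C(C)(C)[C@@H]1CC[C@H]1[C@]2(C)CCC(=O)C(C)(C)O[C@H]2CC[C@@]1(C)O | target

**Totals**
Total steps: 18. Longest linear sequence: 16 (steps 1–11 and 14–18, from 1).

**Steps most likely to fail, with fallbacks**

Step 5 (carbonylative coupling; the β,γ-unsaturated α-methylene ketone 6 is sensitive). The fallback sets out from 3 and comes back at 6. Wittig reaction of 3 with Ph3P=CHOMe gives the dienyl methyl ether F1. Mild aqueous acid hydrolyses it to the homologated aldehyde F2. Isopropenylmagnesium bromide adds to give the allylic alcohol F3, and Dess–Martin oxidation gives 6.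

Step 6 (7-endo radical closure competes with simple reduction of the C4 radical). The fallback sets out from 5 and comes back at 7. PhSO2Na displaces the chloride to give the allylic sulfone F4. Intermolecular reductive olefin coupling (Fe(acac)3, PhSiH3) of its isopropenyl group with methyl methacrylate gives the sulfonyl ester F5. LiHMDS closes ring C by acylation of the sulfone carbanion with the ester to give the cyclic keto sulfone F6, and Al(Hg) removes the sulfonyl group to give 7.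

Step 16 (the cascade may suffer with the full side chain and its silyl ether present). The fallback sets out from 18 and comes back at 21. TMSOTf/Et3N converts 18 into the phosphonate-substituted silyl enol ether F7. F7 is cyclized on its own with TMSOTf and 2,6-di-tert-butyl-4-methylpyridine to the bicyclic ketophosphonate F8. Horner–Wadsworth–Emmons reaction of F8 with aldehyde 14 (NaH, THF) gives the exocyclic enone F9. Conjugate reduction with a copper hydride made from Cu(OAc)2, a bisphosphine and a silane, followed by equilibrating protonation, gives 21.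

**Further compounds**
F1 | step 5 | (5R)-1-(2-methoxyethenyl)-2-methyl-5-(prop-1-en-2-yl)cyclopent-1-ene | CC1=C(C=COC)[C@H](CC1)C(C)=C
F2 | step 5 | 2-[(5R)-2-methyl-5-(prop-1-en-2-yl)cyclopent-1-en-1-yl]acetaldehyde | CC1=C(CC=O)[C@H](CC1)C(C)=C
F3 | step 5 | 3-methyl-1-[(5R)-2-methyl-5-(prop-1-en-2-yl)cyclopent-1-en-1-yl]but-3-en-2-ol | CC1=C(CC(O)C(C)=C)[C@H](CC1)C(C)=C
F4 | step 6 | ({[(5R)-2-methyl-5-(prop-1-en-2-yl)cyclopent-1-en-1-yl]methyl}sulfonyl)benzene | CC1=C(CS(=O)(=O)c2ccccc2)[C@H](CC1)C(C)=C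
F5 | step 6 | methyl 2,4-dimethyl-4-{(1R)-3-methyl-2-[(phenylsulfonyl)methyl]cyclopent-2-en-1-yl}pentanoate | CC1=C(CS(=O)(=O)c2ccccc2)[C@H](CC1)C(C)(C)CC(C)C(=O)OC
F6 | step 6 | (3aR)-1,4,4,6-tetramethyl-8-(phenylsulfonyl)-2,3,3a,4,5,6,7,8-octahydroazulen-7-one | CC1=C2C(S(=O)(=O)c3ccccc3)C(=O)C(C)CC(C)(C)[C@H]2CC1
F7 | step 16 | dimethyl {4-[(2S,3S)-3-{2-[(2S)-3,3-dimethyloxiran-2-yl]ethyl}-3-methyloxiran-2-yl]-2-(trimethylsilyloxy)but-1-en-1-yl}phosphonate | COP(=O)(OC)C=C(O[Si](C)(C)C)CC[C@@H]1O[C@@]1(C)CC[C@@H]1OC1(C)C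
F8 | step 16 | dimethyl [(3S,5aR,9aS)-2,2,5a-trimethyl-7-oxo-3-(trimethylsilyloxy)decahydro-1-benzoxepin-6-yl]phosphonate | COP(=O)(OC)C1[C@]2(C)CC[C@H](O[Si](C)(C)C)C(C)(C)O[C@H]2CCC1=O
F9 | step 16 | (3S,5aS,9aS)-2,2,5a-trimethyl-6-{2-[(1S,3aS,5R,8aS)-1,4,4,6-tetramethyl-1-(trimethylsilyloxy)-1,2,3,3a,4,5,8,8a-octahydroazulen-5-yl]ethylidene}-3-(trimethylsilyloxy)octahydro-1-benzoxepin-7(2H)-one | CC1=CC[C@H]2[C@H](CC[C@]2(C)O[Si](C)(C)C)C(C)(C)[C@@H]1CC=C1[C@]2(C)CC[C@H](O[Si](C)(C)C)C(C)(C)O[C@H]2CCC1=O
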